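Cuts (isoflavan numbering; TBS = tert-butyldimethylsilyl): first the three O–TBS bonds, then O1–C2 together with C3–H (ring C), then C4–C4a (aromatic Claisen), C3–C1' (Suzuki–Miyaura) and the phenol O–CH2 bond (Williamson). C2, C3 and C4 therefore all come from 2,3-dibromoprop-1-ene.
Enabling feature: O1–C2 and C3–H are vicinal, so removing both leaves the terminal alkene C2=C3 of a 2-(2-arylallyl)phenol. Ring B on C3 makes this the one easily oxidised π bond and stabilises a C3 radical, and the C8a hydroxyl of ring A lies in 6-endo reach of C2.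
Rings A and B are the same unit (oxygen ortho and para to the point of attachment, 1,1-dimethylallyl meta to it). Both are drawn from one bis-TBS ether of 4-(1,1-dimethylallyl)resorcinol, built from 2,4-dihydroxyphenylacetic acid by lactonisation, gem-dimethylation, reduction to the lactol and methylenation.
Forward: the common arene is split into a ring B boronate and a ring A phenol. The phenol takes the allylic bromide of the three-carbon linchpin and the boronate its vinylic bromide, a [3,3] shift moves the chain from oxygen to C4a, ring C closes last, and desilylation ends the route.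
Stereochemistry: C3 is the only stereocentre. It is created in the ring closure, when the planar C3 radical takes a hydrogen atom from an axially chiral arenethiol, and no later step can disturb it.

Key step: step 13

Assumption: the sense of induction of an axially chiral arenethiol toward the C3 radical cannot be derived from a model, so the route is written with whichever enantiomer of 2'-methoxy-1,1'-binaphthalene-2-thiol (a known compound, from BINOL by monomethylation, thiocarbamoylation, Newman–Kwart rearrangement and reduction; as a catalyst it is not counted in the steps) favours 3R.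

Step 1
Reactants: 1 2,4-dihydroxyphenylacetic acid
Product: 2 6-hydroxy-1-benzofuran-2(3H)-one
Conditions: p-TsOH·H2O (5 mol %), toluene, reflux, Dean–Stark trap
Reagents that add atoms: none
Why: Acid-catalysed lactonisation (intramolecular Fischer esterification) in which only the hydroxyl ortho to the side chain can reach the carboxyl group through a five-membered ring, with azeotropic removal of water pulling the equilibrium over.

Step 2
Reactants: 2 6-hydroxy-1-benzofuran-2(3H)-one
Product: 3 6-(tert-butyldimethylsilyloxy)-1-benzofuran-2(3H)-one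
Conditions: TBSCl, imidazole, DMF, 0 °C → rt
Reagents that add atoms: tert-butyldimethylsilyl chloride, CC(C)(C)[Si](C)(C)Cl
Why: Imidazole-promoted O-silylation of the one remaining phenol, which keeps oxygen out of the alkylation that follows and installs the group that ring B keeps on O2' to the end.

Step 3
Reactants: 3 6-(tert-butyldimethylsilyloxy)-1-benzofuran-2(3H)-one
Product: 5 6-(tert-butyldimethylsilyloxy)-3,3-dimethyl-1-benzofuran-2(3H)-one, via monomethyl lactone 4 (not isolated)
Conditions: NaH (2.3 equiv), MeI (4 equiv), THF, 0 °C → rt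
Reagents that add atoms: iodomethane, CI
Why: Exhaustive enolate C-alkylation: C3–H of a benzofuran-2(3H)-one is unusually acidic because its enolate is an aromatic 2-oxidobenzofuran, the soft electrophile reacts at carbon, and with iodomethane present from the start the monomethyl lactone 4 is deprotonated and methylated again before it can condense with itself.

Step 4
Reactants: 5 6-(tert-butyldimethylsilyloxy)-3,3-dimethyl-1-benzofuran-2(3H)-one
Product: 6 6-(tert-butyldimethylsilyloxy)-3,3-dimethyl-2,3-dihydro-1-benzofuran-2-ol (racemic lactol)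
Conditions: i-Bu2AlH (1.1 equiv), toluene, −78 °C; then MeOH, aq. potassium sodium tartrate
Reagents that add atoms: none
Why: Partial reduction of a lactone with i-Bu2AlH, in which the aluminium hemiacetal next to the quaternary carbon is stable at −78 °C and is released as the lactol (a racemic, inconsequential centre) only on work-up.

Step 5
Reactants: 6 6-(tert-butyldimethylsilyloxy)-3,3-dimethyl-2,3-dihydro-1-benzofuran-2-ol
Product: 8 5-(tert-butyldimethylsilyloxy)-2-(2-methylbut-3-en-2-yl)phenol, via ring-opened hydroxy aldehyde 7 (not isolated)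
Conditions: Ph3PCH3Br (3 equiv), KN(SiMe3)2 (2.9 equiv), THF, 0 °C → rt
Reagents that add atoms: methyltriphenylphosphonium bromide, C[P+](c1ccccc1)(c1ccccc1)c1ccccc1.[Br-]
Why: Wittig methylenation: excess ylide deprotonates the lactol, the ring-opened phenoxide aldehyde 7 cannot enolise, and its only reaction is olefination to the 1,1-dimethylallyl (reverse prenyl) group.

Step 6
Reactants: 8 5-(tert-butyldimethylsilyloxy)-2-(2-methylbut-3-en-2-yl)phenol
Product: 9 2,4-bis(tert-butyldimethylsilyloxy)-1-(2-methylbut-3-en-2-yl)benzene
Conditions: TBSOTf, 2,6-lutidine, CH2Cl2, 0 °C → rt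
Reagents that add atoms: tert-butyldimethylsilyl trifluoromethanesulfonate, CC(C)(C)[Si](C)(C)OS(=O)(=O)C(F)(F)F
Why: Silylation with the silyl triflate and a hindered pyridine base, the standard answer to a phenol flanked by a quaternary carbon, run acid-free so that the ortho 1,1-dimethylallyl group cannot cyclise onto the oxygen.

Step 7
Reactants: 9 2,4-bis(tert-butyldimethylsilyloxy)-1-(2-methylbut-3-en-2-yl)benzene
Product: 10 1-bromo-2,4-bis(tert-butyldimethylsilyloxy)-5-(2-methylbut-3-en-2-yl)benzene
Conditions: NBS (1.0 equiv), CH2Cl2–MeCN, −10 °C, dark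
Reagents that add atoms: N-bromosuccinimide, O=C1CCC(=O)N1Br
Why: Electrophilic aromatic bromination directed by both oxygens to the one open position that is para to one and ortho to the other (the site between the two silyloxy groups is shielded), the doubly activated ring reacting far faster with NBS than the monosubstituted neopentyl-type vinyl group.

Step 8
Reactants: 10 1-bromo-2,4-bis(tert-butyldimethylsilyloxy)-5-(2-methylbut-3-en-2-yl)benzene
Product: 11 2-[2,4-bis(tert-butyldimethylsilyloxy)-5-(2-methylbut-3-en-2-yl)phenyl]-4,4,5,5-tetramethyl-1,3,2-dioxaborolane (ring B boronate)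
Conditions: B2pin2, PdCl2(dppf) (5 mol %), KOAc, 1,4-dioxane, 85 °C
Reagents that add atoms: bis(pinacolato)diboron, CC1(C)OB(OC1(C)C)B1OC(C)(C)C(C)(C)O1
Why: Miyaura borylation, chosen over halogen–lithium exchange because an aryllithium ortho to a silyloxy group would undergo retro-Brook O-to-C silyl migration, and mild enough (acetate base) for the aryl silyl ethers.

Step 9
Reactants: 9 2,4-bis(tert-butyldimethylsilyloxy)-1-(2-methylbut-3-en-2-yl)benzene
Product: 12 3-(tert-butyldimethylsilyloxy)-4-(2-methylbut-3-en-2-yl)phenol (ring A phenol)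
Conditions: Bu4NF (1.0 equiv), AcOH (1.0 equiv), THF, −40 → −10 °C
Reagents that add atoms: none
Why: Sterically differentiated fluoride desilylation: the silyl ether with two ortho hydrogens is attacked much faster than the one pressed against the quaternary benzylic carbon, and the acetic acid buffer stops phenoxide-mediated silyl scrambling.

Step 10
Reactants: 12 3-(tert-butyldimethylsilyloxy)-4-(2-methylbut-3-en-2-yl)phenol; 13 2,3-dibromoprop-1-ene
Product: 14 4-[(2-bromoprop-2-en-1-yl)oxy]-2-(tert-butyldimethylsilyloxy)-1-(2-methylbut-3-en-2-yl)benzene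
Conditions: K2CO3, acetone, 50 °C
Reagents that add atoms: none
Why: Williamson ether synthesis in which the phenoxide displaces only the allylic bromide of 13 by SN2, the vinylic C–Br bond being inert to substitution and kept for the next step.

Step 11
Reactants: 14 4-[(2-bromoprop-2-en-1-yl)oxy]-2-(tert-butyldimethylsilyloxy)-1-(2-methylbut-3-en-2-yl)benzene; 11 ring B boronate
Product: 15 1-{3-[3-(tert-butyldimethylsilyloxy)-4-(2-methylbut-3-en-2-yl)phenoxy]prop-1-en-2-yl}-2,4-bis(tert-butyldimethylsilyloxy)-5-(2-methylbut-3-en-2-yl)benzene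
Conditions: Pd(OAc)2 (3 mol %), SPhos (6 mol %), K3PO4, THF–H2O (10:1), 45 °C
Reagents that add atoms: none
Why: Suzuki–Miyaura coupling of an alkenyl bromide with an arylboronate, in which zerovalent palladium inserts into the vinylic C–Br bond, the bulky electron-rich phosphine copes with the ortho-silyloxy boronate at a temperature low enough to limit protodeboronation and silyl loss, and any ionisation of the allyl aryl ether would be degenerate because the 2-aryl-π-allyl unit is symmetrical.

Step 12
Reactants: 15 1-{3-[3-(tert-butyldimethylsilyloxy)-4-(2-methylbut-3-en-2-yl)phenoxy]prop-1-en-2-yl}-2,4-bis(tert-butyldimethylsilyloxy)-5-(2-methylbut-3-en-2-yl)benzene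
Product: 17 2-{2-[2,4-bis(tert-butyldimethylsilyloxy)-5-(2-methylbut-3-en-2-yl)phenyl]prop-2-en-1-yl}-5-(tert-butyldimethylsilyloxy)-4-(2-methylbut-3-en-2-yl)phenol, via ortho-dienone 16 (not isolated)
Conditions: PhNEt2, 185 °C, argon, sealed tube
Reagents that add atoms: none
Why: Aromatic Claisen rearrangement ([3,3]-sigmatropic shift, then tautomerisation of dienone 16): of the two ortho positions C8 is screened by the C7 silyloxy group, which the neighbouring quaternary carbon pushes toward it, so the allyl unit should migrate to C4a, while the amine solvent suppresses acid-catalysed Markovnikov cyclisation and the silyl groups on O7 and O4' prevent abnormal-Claisen isomerisation of the 1,1-dimethylallyl groups.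

Step 13
Reactants: 17 2-{2-[2,4-bis(tert-butyldimethylsilyloxy)-5-(2-methylbut-3-en-2-yl)phenyl]prop-2-en-1-yl}-5-(tert-butyldimethylsilyloxy)-4-(2-methylbut-3-en-2-yl)phenol
Product: 19 (3R)-7,2',4'-tris(tert-butyldimethylsilyloxy)-6,5'-bis(2-methylbut-3-en-2-yl)isoflavan, via C3 benzylic radical 18 (not isolated)
Conditions: 9-mesityl-10-methylacridinium tetrafluoroborate (5 mol %), 2'-methoxy-1,1'-binaphthalene-2-thiol (20 mol %, enantiomer chosen for the configuration of 19), ClCH2CH2Cl (0.05 M, degassed), 450 nm LED, −20 °C
Reagents that add atoms: none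
Why: Proposed new method: the photoexcited acridinium removes one electron from the ring B-conjugated 1,1-disubstituted alkene of 17, the C8a hydroxyl adds to the terminal carbon of the radical cation (O1–C2 bond, 6-endo-trig closure of ring C), loss of the proton leaves the planar tertiary benzylic radical 18, this takes a hydrogen atom from the S–H bond, and the thiyl radical is reduced by the acridinyl radical and reprotonated, so that both catalysts are returned. The closest known reaction types are the racemic acridinium/arenethiol anti-Markovnikov hydroetherification of alkenols and the enantioselective hydrogen-atom transfer from carbohydrate-derived or cysteine-peptide thiols to prochiral tertiary carbon radicals; their combination, with a phenol as nucleophile and a benzylic radical as acceptor, has not been demonstrated. C3 is the only new stereocentre and is under pure catalyst control: the binaphthyl wall next to sulfur has to distinguish the C2H2–O1 flank of 18 from the C4H2–aryl flank, a difference to which the O2' silyloxy group, forced toward one of these flanks, should add, and low temperature in a weakly polar solvent is chosen to sharpen it. An arenethiol (S–H roughly 79 kcal/mol) is preferred to an alkanethiol (roughly 87) because the new tertiary benzylic C3–H bond is worth only about 84 kcal/mol, so the transfer is downhill and the thiyl radical cannot abstract the hydrogen again and racemise 19. Regioselectivity follows from the ring B-stabilised radical (attack at the inner carbon would leave a primary radical), chemoselectivity from the far higher oxidation potential of the two isolated vinyl groups, which no hydrogenation of an isoflavene could be expected to spare, and the silyl group on O2' shuts off the rival 5-endo closure to a dihydrobenzofuran.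

Step 14
Reactants: 19 (3R)-7,2',4'-tris(tert-butyldimethylsilyloxy)-6,5'-bis(2-methylbut-3-en-2-yl)isoflavan
Product: 20 manuifolin E, (3R)-7,2',4'-trihydroxy-6,5'-bis(2-methylbut-3-en-2-yl)isoflavan
Conditions: Bu4NF (4 equiv), AcOH (4 equiv), THF, 0 °C → rt
Reagents that add atoms: none
Why: Fluoride cleavage of the three aryl silyl ethers under acetic acid buffering, conditions that touch neither the vinyl groups nor the non-acidic C3–H, so the 3R configuration is carried unchanged into the target.

Compound list
1 | 2,4-dihydroxyphenylacetic acid | O=C(O)Cc1ccc(O)cc1O | starting material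
2 | 6-hydroxy-1-benzofuran-2(3H)-one | O=C1Cc2ccc(O)cc2O1 | intermediate
3 | 6-(tert-butyldimethylsilyloxy)-1-benzofuran-2(3H)-one | O=C1Cc2ccc(O[Si](C)(C)C(C)(C)C)cc2O1 | intermediate
4 | 6-(tert-butyldimethylsilyloxy)-3-methyl-1-benzofuran-2(3H)-one (racemic, not isolated) | CC1C(=O)Oc2cc(O[Si](C)(C)C(C)(C)C)ccc21 | intermediate
5 | 6-(tert-butyldimethylsilyloxy)-3,3-dimethyl-1-benzofuran-2(3H)-one | CC1(C)C(=O)Oc2cc(O[Si](C)(C)C(C)(C)C)ccc21 | intermediate
6 | 6-(tert-butyldimethylsilyloxy)-3,3-dimethyl-2,3-dihydro-1-benzofuran-2-ol (racemic) | CC1(C)C(O)Oc2cc(O[Si](C)(C)C(C)(C)C)ccc21 | intermediate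
7 | 2-[4-(tert-butyldimethylsilyloxy)-2-hydroxyphenyl]-2-methylpropanal (not isolated) | CC(C)(C=O)c1ccc(O[Si](C)(C)C(C)(C)C)cc1O | intermediate
8 | 5-(tert-butyldimethylsilyloxy)-2-(2-methylbut-3-en-2-yl)phenol | C=CC(C)(C)c1ccc(O[Si](C)(C)C(C)(C)C)cc1O | intermediate
9 | 2,4-bis(tert-butyldimethylsilyloxy)-1-(2-methylbut-3-en-2-yl)benzene | C=CC(C)(C)c1ccc(O[Si](C)(C)C(C)(C)C)cc1O[Si](C)(C)C(C)(C)C | intermediate
10 | 1-bromo-2,4-bis(tert-butyldimethylsilyloxy)-5-(2-methylbut-3-en-2-yl)benzene | C=CC(C)(C)c1cc(Br)c(O[Si](C)(C)C(C)(C)C)cc1O[Si](C)(C)C(C)(C)C | intermediate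
11 | 2-[2,4-bis(tert-butyldimethylsilyloxy)-5-(2-methylbut-3-en-2-yl)phenyl]-4,4,5,5-tetramethyl-1,3,2-dioxaborolane | C=CC(C)(C)c1cc(B2OC(C)(C)C(C)(C)O2)c(O[Si](C)(C)C(C)(C)C)cc1O[Si](C)(C)C(C)(C)C | intermediate
12 | 3-(tert-butyldimethylsilyloxy)-4-(2-methylbut-3-en-2-yl)phenol | C=CC(C)(C)c1ccc(O)cc1O[Si](C)(C)C(C)(C)C | intermediate
13 | 2,3-dibromoprop-1-ene | C=C(Br)CBr | starting material
14 | 4-[(2-bromoprop-2-en-1-yl)oxy]-2-(tert-butyldimethylsilyloxy)-1-(2-methylbut-3-en-2-yl)benzene | C=C(Br)COc1ccc(C(C)(C)C=C)c(O[Si](C)(C)C(C)(C)C)c1 | intermediate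
15 | 1-{3-[3-(tert-butyldimethylsilyloxy)-4-(2-methylbut-3-en-2-yl)phenoxy]prop-1-en-2-yl}-2,4-bis(tert-butyldimethylsilyloxy)-5-(2-methylbut-3-en-2-yl)benzene | C=C(COc1ccc(C(C)(C)C=C)c(O[Si](C)(C)C(C)(C)C)c1)c1cc(C(C)(C)C=C)c(O[Si](C)(C)C(C)(C)C)cc1O[Si](C)(C)C(C)(C)C | intermediate
16 | 6-{2-[2,4-bis(tert-butyldimethylsilyloxy)-5-(2-methylbut-3-en-2-yl)phenyl]prop-2-en-1-yl}-3-(tert-butyldimethylsilyloxy)-4-(2-methylbut-3-en-2-yl)cyclohexa-2,4-dien-1-one (racemic, not isolated) | C=C(CC1C=C(C(C)(C)C=C)C(O[Si](C)(C)C(C)(C)C)=CC1=O)c1cc(C(C)(C)C=C)c(O[Si](C)(C)C(C)(C)C)cc1O[Si](C)(C)C(C)(C)C | intermediate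
17 | 2-{2-[2,4-bis(tert-butyldimethylsilyloxy)-5-(2-methylbut-3-en-2-yl)phenyl]prop-2-en-1-yl}-5-(tert-butyldimethylsilyloxy)-4-(2-methylbut-3-en-2-yl)phenol | C=C(Cc1cc(C(C)(C)C=C)c(O[Si](C)(C)C(C)(C)C)cc1O)c1cc(C(C)(C)C=C)c(O[Si](C)(C)C(C)(C)C)cc1O[Si](C)(C)C(C)(C)C | intermediate
18 | 7,2',4'-tris(tert-butyldimethylsilyloxy)-6,5'-bis(2-methylbut-3-en-2-yl)isoflavan-3-yl radical (not isolated) | C=CC(C)(C)c1cc2c(cc1O[Si](C)(C)C(C)(C)C)OC[C](c1cc(C(C)(C)C=C)c(O[Si](C)(C)C(C)(C)C)cc1O[Si](C)(C)C(C)(C)C)C2 | intermediate
19 | (3R)-7,2',4'-tris(tert-butyldimethylsilyloxy)-6,5'-bis(2-methylbut-3-en-2-yl)isoflavan | C=CC(C)(C)c1cc2c(cc1O[Si](C)(C)C(C)(C)C)OC[C@@H](c1cc(C(C)(C)C=C)c(O[Si](C)(C)C(C)(C)C)cc1O[Si](C)(C)C(C)(C)C)C2 | intermediate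
20 | manuifolin E, (3R)-7,2',4'-trihydroxy-6,5'-bis(2-methylbut-3-en-2-yl)isoflavan | C=CC(C)(C)c1cc2c(cc1O)OC[C@@H](c1cc(C(C)(C)C=C)c(O)cc1O)C2 | target

Total step count: 14.
Longest linear sequence: 12 steps (steps 1–8 and 11–14; the branch through steps 9 and 10 is equally long).

Steps most likely to fail

1. Step 13.
- What may go wrong: weak facial discrimination in the hydrogen-atom transfer, since the two flanks of the C3 radical differ only as CH2–O and CH2–aryl. Thiol may also be lost through radical addition to the vinyl groups, and the free phenol ring may be oxidised unproductively.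
- Fallback: it uses known chemistry only, needs no light, sets out from 17 and comes back to the route at 19. Copper-catalysed enantioselective protoboration of 1,1-disubstituted aryl alkenes (CuCl, a chiral imidazolinium salt as carbene precursor in the enantiomeric form that gives R, KOt-Bu, B2pin2, MeOH, THF, −15 °C) should add boron to C2 and hydrogen to C3 of the aryl-conjugated alkene only. The isolated neopentyl-type vinyl groups lack the aryl activation that Cu–B addition needs, and the phenol, like the added methanol, merely serves as proton source for the C–Cu bond. This should give the (R)-configured primary pinacol boronate F1. Oxidation with NaBO3·4H2O in THF–H2O turns C–B into C–O without touching the stereocentre and gives the (R)-configured phenol alcohol F2. Mitsunobu etherification (PPh3, DIAD, THF, 0 °C) then closes O1–C2 at the primary carbon to give 19.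

2. Step 12.
- What may go wrong: partial migration of the allyl unit to C8, and thermal wear at 185 °C (Markovnikov cyclisation of the liberated phenol onto the styrene, loss of silyl groups).
- Fallback: it makes the C4–C4a bond by cross-coupling at a position already fixed by the bromination of step 7, sets out from 11 and 13 and comes back at 17. Zerovalent palladium ionises the allylic C–Br bond of 13 far faster than it inserts into the vinylic one. Boronate 11 with a threefold excess of 13 (Pd(PPh3)4, K2CO3, THF–H2O, 40 °C) should therefore give the 2-bromoallyl arene F3. One equivalent of Bu4NF/AcOH at low temperature removes the silyl group next to the CH2 group in preference to the one next to the quaternary carbon and gives the 2-(2-bromoallyl)phenol F4. A second portion of 11 is then coupled to the vinylic bromide under the conditions of step 11, which tolerate a free phenol, to give 17.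

3. Step 9.
- What may go wrong: incomplete discrimination between the two silyl ethers, showing up as over-cleavage or as silyl scrambling through the phenoxide.
- Fallback: it moves the selection from bond breaking to bond making, sets out from 8 and comes back at 14. Complete desilylation of 8 (Bu4NF, AcOH, THF, 0 °C) gives 4-(2-methylbut-3-en-2-yl)benzene-1,3-diol F5. One equivalent of 13 with K2CO3 in acetone alkylates the unhindered hydroxyl, the other being shielded by the quaternary carbon, and gives the mono(2-bromoallyl) ether F6. TBSOTf with 2,6-lutidine caps the hindered hydroxyl to give 14.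

Further compounds
F1 | step 13 | 2-{(2R)-2-[2,4-bis(tert-butyldimethylsilyloxy)-5-(2-methylbut-3-en-2-yl)phenyl]-3-[4-(tert-butyldimethylsilyloxy)-2-hydroxy-5-(2-methylbut-3-en-2-yl)phenyl]propyl}-4,4,5,5-tetramethyl-1,3,2-dioxaborolane | CC1(C)OB(OC1(C)C)C[C@@H](c1cc(C(C)(C)C=C)c(O[Si](C)(C)C(C)(C)C)cc1O[Si](C)(C)C(C)(C)C)Cc1cc(C(C)(C)C=C)c(O[Si](C)(C)C(C)(C)C)cc1O
F2 | step 13 | (2R)-2-[2,4-bis(tert-butyldimethylsilyloxy)-5-(2-methylbut-3-en-2-yl)phenyl]-3-[4-(tert-butyldimethylsilyloxy)-2-hydroxy-5-(2-methylbut-3-en-2-yl)phenyl]propan-1-ol | OC[C@@H](c1cc(C(C)(C)C=C)c(O[Si](C)(C)C(C)(C)C)cc1O[Si](C)(C)C(C)(C)C)Cc1cc(C(C)(C)C=C)c(O[Si](C)(C)C(C)(C)C)cc1O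
F3 | step 12 | 1-(2-bromoprop-2-en-1-yl)-2,4-bis(tert-butyldimethylsilyloxy)-5-(2-methylbut-3-en-2-yl)benzene | C=C(Br)Cc1cc(C(C)(C)C=C)c(O[Si](C)(C)C(C)(C)C)cc1O[Si](C)(C)C(C)(C)C
F4 | step 12 | 2-(2-bromoprop-2-en-1-yl)-5-(tert-butyldimethylsilyloxy)-4-(2-methylbut-3-en-2-yl)phenol | C=C(Br)Cc1cc(C(C)(C)C=C)c(O[Si](C)(C)C(C)(C)C)cc1O
F5 | step 9 | 4-(2-methylbut-3-en-2-yl)benzene-1,3-diol | C=CC(C)(C)c1ccc(O)cc1O
F6 | step 9 | 5-[(2-bromoprop-2-en-1-yl)oxy]-2-(2-methylbut-3-en-2-yl)phenol | C=C(Br)COc1ccc(C(C)(C)C=C)c(O)c1
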